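**Plan**

1. Retrosynthesis (flavan numbering; ring A = benzo ring of the chroman, ring C = its pyran ring, ring D = the methylated phenol ring): cut the ring D–vinyl bond (Suzuki–Miyaura), take the vinylboron unit back to a C8 formyl group, then open ring C at C4–C3 and O1–C2 in one oxa-(4+2) disconnection to styrene and an o-quinone methide.
2. Enabling feature: O1 and C4 sit on the neighbouring ring A carbons C8a and C4a, and C4a is ortho/para to the oxygens at C5, C7 and C8a, so the ArCH2/ArO pair is a latent, strongly stabilised heterodiene C4=C4a–C8a=O1; C2 carries a phenyl group, so the two-atom partner is styrene.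
3. Precursor design: the heterodiene comes from the symmetric 2-hydroxy-4,6-dimethoxybenzene-1,3-dicarbaldehyde by reduction of one formyl group; the other formyl group (the future C8 vinyl carbon) stays on during the cycloaddition, deactivates ring A against self-alkylation and removes any later C6/C8 regiochemical question.
4. Forward order: ring A from 1,3,5-trimethoxybenzene, then ring C by the cycloaddition, then C8 formyl to (E)-alkenylboronate, then coupling with the iodophenol of ring D (made from 2,6-dimethoxytoluene through symmetric intermediates).
5. Stereochemistry: C2 (S) is set by the chiral Brønsted acid in the cycloaddition; the E alkene is set in the boron-Wittig step and retained in the cross-coupling.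

Key step: step 4

Assumption: the sense of induction of the chiral acid in step 4 cannot be predicted with certainty; the (S)-configured acid is written, and its mirror image would be used if it led to the 2R series.

**Route**

Step 1
Reactants: 1 1,3,5-trimethoxybenzene
Product: 2 2,4,6-trimethoxybenzene-1,3-dicarbaldehyde
Conditions: Cl2CHOMe (3 equiv), TiCl4 (4 equiv), CH2Cl2, 0 °C → rt; then ice/1 M HCl
Reagents that add atoms: dichloromethyl methyl ether, COC(Cl)Cl (formyl carbons); water, O (formyl oxygens, on hydrolysis)
Why: Rieche formylation (electrophilic aromatic substitution with TiCl4-activated dichloromethyl methyl ether) is strong enough to formylate this ring twice, and the second formyl group can only enter one of two equivalent positions still flanked by two methoxy groups, so 2 is the only dialdehyde possible.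

Step 2
Reactants: 2 2,4,6-trimethoxybenzene-1,3-dicarbaldehyde
Product: 3 2-hydroxy-4,6-dimethoxybenzene-1,3-dicarbaldehyde
Conditions: BCl3 (1.1 equiv), CH2Cl2, −78 → 0 °C; then H2O
Reagents that add atoms: none
Why: Chelation-assisted ortho-demethylation by BCl3 should select the C2 methoxy group, because it is flanked by two formyl groups, is twisted out of the ring plane (the most Lewis-basic ether oxygen, with either carbonyl able to hold the boron) and loses steric compression on cleavage, whereas the 4- and 6-methoxy groups lie in plane and are conjugated.

Step 3
Reactants: 3 2-hydroxy-4,6-dimethoxybenzene-1,3-dicarbaldehyde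
Product: 4 2-hydroxy-3-(hydroxymethyl)-4,6-dimethoxybenzaldehyde
Conditions: NaBH4 (0.3 equiv), THF/MeOH, −20 °C; pH 7 buffer work-up; used promptly
Reagents that add atoms: none
Why: Borohydride reduction with a deficit of hydride should stop largely after one formyl group, since the two are equivalent by symmetry (no site question) and, once one is reduced, the remaining one becomes the full vinylogous carboxylate of the phenolate and is less electrophilic.

Step 4
Reactants: 4 2-hydroxy-3-(hydroxymethyl)-4,6-dimethoxybenzaldehyde; 5 styrene
Product: 7 (2S)-5,7-dimethoxy-2-phenyl-3,4-dihydro-2H-chromene-8-carbaldehyde, via o-quinone methide 6 (not isolated)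
Conditions: styrene (5 equiv), (S)-3,3'-bis(2,4,6-triisopropylphenyl)-1,1'-binaphthyl-2,2'-diyl N-triflylphosphoramide (5 mol %), 5 Å MS, PhMe, 0 °C → rt, slow addition of 4
Reagents that add atoms: none
Why: Proposed new method: the acid dehydrates 4 to the o-quinone methide 6, which stays hydrogen-bonded to the chiral phosphoramide through its carbonyl oxygen (the neighbouring formyl oxygen offers a second contact), and the terminal carbon of styrene attacks the exocyclic methylene (bond C4–C3) while the developing benzylic cation collapses onto the carbonyl oxygen (bond O1–C2) in an asynchronous inverse-electron-demand oxa-(4+2) cycloaddition. The closest known reaction type is the chiral N-triflylphosphoramide-catalysed (4+2) cycloaddition of styrenes with o-quinone methides that carry an aryl group on the methide carbon, and asymmetric Prins-type (4+2) reactions of styrenes with formaldehyde-derived cations under strong chiral Brønsted acids show that an unsubstituted CH2 electrophile can still be steered at the styrene terminus; new here is the methide-unsubstituted, formyl-bearing o-quinone methide. Ring C is closed in the intermolecular (4+2) mode, four atoms (C4, C4a, C8a, O1) coming from 6 and two (C3, C2) from styrene, with the C4–C3 bond leading. The only new stereocentre, C2, is under pure catalyst control: the chiral counter-anion selects the face of styrene within the hydrogen-bonded ion pair. The step needs regioselectivity (phenyl at C2), which follows from the polarity match of the nucleophilic styrene CH2 with the electrophilic methide carbon, and chemoselectivity for styrene over arene alkylation or self-condensation of 6, which the formyl group secures because it is conjugated to all three ring oxygens, silences C6 of substrate and product as a Friedel–Crafts nucleophile and raises the electrophilicity of 6, with slow addition keeping 6 dilute. A second annulation is impossible because only one hydroxymethyl arm is present and the phenolic oxygen is consumed.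

Step 5
Reactants: 7 (2S)-5,7-dimethoxy-2-phenyl-3,4-dihydro-2H-chromene-8-carbaldehyde
Product: 8 2-[(E)-2-[(2S)-5,7-dimethoxy-2-phenyl-3,4-dihydro-2H-chromen-8-yl]ethenyl]-4,4,5,5-tetramethyl-1,3,2-dioxaborolane
Conditions: CH2(Bpin)2 (1.3 equiv), LiTMP (1.3 equiv), THF, 0 °C; then 7, −78 °C → rt; H2O quench
Reagents that add atoms: bis[(pinacolato)boryl]methane, CC1(C)OB(CB2OC(C)(C)C(C)(C)O2)OC1(C)C
Why: Boron-Wittig olefination, in which the lithiated geminal bis(boronate) adds to the non-enolisable aldehyde and syn B–O elimination should give the trans alkenylboronate (the bulky di-ortho-substituted aryl group reinforcing E selectivity), while the C2 stereocentre, a benzylic ether without an acidifying group, is not touched by the base, which is consumed before 7 is added.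

Step 6
Reactants: 9 2,6-dimethoxytoluene
Product: 11 3,5-dimethoxy-4-methylphenol, via arylboronate 10 (not isolated)
Conditions: B2pin2 (0.6 equiv), [Ir(OMe)(cod)]2 (1.5 mol %), 4,4'-di-tert-butyl-2,2'-bipyridine (3 mol %), THF, 80 °C; then H2O2, NaOH, THF/H2O, 0 °C
Reagents that add atoms: bis(pinacolato)diboron, CC1(C)OB(B2OC(C)(C)C(C)(C)O2)OC1(C)C (boron of intermediate 10 only); hydrogen peroxide, OO (the phenol oxygen)
Why: Sterically controlled iridium-catalysed C–H borylation should attack the only ring C–H that is not ortho to a substituent (para to the methyl group), and alkaline peroxide oxidation of the C–B bond in the same flask gives the phenol at that position (one-pot borylation/oxidation).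

Step 7
Reactants: 11 3,5-dimethoxy-4-methylphenol
Product: 12 2-iodo-3,5-dimethoxy-4-methylphenol
Conditions: NIS (1.0 equiv), CH2Cl2, −40 → 0 °C, dark
Reagents that add atoms: N-iodosuccinimide, O=C1CCC(=O)N1I
Why: Electrophilic aromatic iodination of a phenol whose two open positions are equivalent by symmetry (the para position carries the methyl group), so one equivalent of NIS at low temperature can give only 12 as the mono-iodide.

Step 8
Reactants: 8 2-[(E)-2-[(2S)-5,7-dimethoxy-2-phenyl-3,4-dihydro-2H-chromen-8-yl]ethenyl]-4,4,5,5-tetramethyl-1,3,2-dioxaborolane; 12 2-iodo-3,5-dimethoxy-4-methylphenol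
Product: 13 2-[(E)-2-[(2S)-5,7-dimethoxy-2-phenyl-3,4-dihydro-2H-chromen-8-yl]ethenyl]-3,5-dimethoxy-4-methylphenol
Conditions: Pd(OAc)2 (5 mol %), SPhos (10 mol %), K3PO4 (3 equiv), 1,4-dioxane/H2O (5:1), 70 °C, degassed; pH 6–7 work-up, light excluded
Reagents that add atoms: none
Why: Suzuki–Miyaura coupling proceeds with retention of alkene geometry, the electron-rich biarylphosphine SPhos supports oxidative addition and reductive elimination at the di-ortho-substituted, electron-rich aryl iodide, the free phenol is tolerated as its phenoxide, and the basic medium spares the acid-sensitive o-hydroxystilbene, so no protecting group is needed.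

**Compound list**

1 | 1,3,5-trimethoxybenzene | COc1cc(OC)cc(OC)c1 | starting material
2 | 2,4,6-trimethoxybenzene-1,3-dicarbaldehyde | COc1cc(OC)c(C=O)c(OC)c1C=O | intermediate
3 | 2-hydroxy-4,6-dimethoxybenzene-1,3-dicarbaldehyde | COc1cc(OC)c(C=O)c(O)c1C=O | intermediate
4 | 2-hydroxy-3-(hydroxymethyl)-4,6-dimethoxybenzaldehyde | COc1cc(OC)c(C=O)c(O)c1CO | intermediate
5 | styrene | C=Cc1ccccc1 | starting material
6 | o-quinone methide 2,4-dimethoxy-5-methylidene-6-oxocyclohexa-1,3-diene-1-carbaldehyde (formed in the flask) | C=C1C(OC)=CC(OC)=C(C=O)C1=O | intermediate
7 | (2S)-5,7-dimethoxy-2-phenyl-3,4-dihydro-2H-chromene-8-carbaldehyde | O=Cc1c(OC)cc(OC)c2c1O[C@H](c1ccccc1)CC2 | intermediate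
8 | 2-[(E)-2-[(2S)-5,7-dimethoxy-2-phenyl-3,4-dihydro-2H-chromen-8-yl]ethenyl]-4,4,5,5-tetramethyl-1,3,2-dioxaborolane | CC1(C)OB(/C=C/c2c(OC)cc(OC)c3c2O[C@H](c2ccccc2)CC3)OC1(C)C | intermediate
9 | 2,6-dimethoxytoluene | Cc1c(OC)cccc1OC | starting material
10 | 2-(3,5-dimethoxy-4-methylphenyl)-4,4,5,5-tetramethyl-1,3,2-dioxaborolane (formed in the flask) | Cc1c(OC)cc(B2OC(C)(C)C(C)(C)O2)cc1OC | intermediate
11 | 3,5-dimethoxy-4-methylphenol | Cc1c(OC)cc(O)cc1OC | intermediate
12 | 2-iodo-3,5-dimethoxy-4-methylphenol | Cc1c(OC)cc(O)c(I)c1OC | intermediate
13 | 2-[(E)-2-[(2S)-5,7-dimethoxy-2-phenyl-3,4-dihydro-2H-chromen-8-yl]ethenyl]-3,5-dimethoxy-4-methylphenol | COc1cc(O)c(/C=C/c2c(OC)cc(OC)c3c2O[C@H](c2ccccc2)CC3)c(OC)c1C | target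

**Step count and risks**

Total step count: 8. Longest linear sequence: 6 steps (steps 1, 2, 3, 4, 5, 8).

Steps most likely to fail:

Step 4 (proposed new method). The methide carbon carries no substituent to relay chirality, so the chiral anion may discriminate the two faces of styrene poorly. In addition, oligomerisation or acetalisation of the o-quinone methide may outrun the slow capture by the weakly nucleophilic styrene. The fallback uses known chemistry, sets out from 4 and returns at 7, and moves the stereo-defining event from the cycloaddition to a hydrogenation. Heating 4 in toluene with trimethyl[(1-phenylethenyl)oxy]silane (the silyl enol ether of acetophenone), a far better dienophile for thermally generated o-quinone methides, should give racemic 5,7-dimethoxy-2-phenyl-2-(trimethylsilyloxy)chroman-8-carbaldehyde F1. Catalytic TsOH in warm toluene should then eliminate trimethylsilanol to give the flav-2-ene 5,7-dimethoxy-2-phenyl-4H-chromene-8-carbaldehyde F2. Asymmetric hydrogenation of its enol ether double bond with the cationic iridium phosphine–oxazoline catalyst [Ir(cod)(tBu-PHOX)][B(C6H3-3,5-(CF3)2)4] under H2 in CH2Cl2 (ligand enantiomer chosen to deliver 2S) should give 7.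

Step 2. Site selectivity of the ether cleavage may be lost, with demethylation at the 4- or 6-methoxy group or double demethylation. The fallback sets out from 1 and returns at 3, placing the hydroxyl group before the second formyl group so that no choice between methoxy groups arises. Vilsmeier mono-formylation (POCl3, DMF) should give 2,4,6-trimethoxybenzaldehyde F3. BCl3 then cleaves one of its two equivalent ortho methoxy groups (the para one has no chelating partner) to give 2-hydroxy-4,6-dimethoxybenzaldehyde F4. Ortho-specific formylation through the magnesium phenoxide (MgCl2, Et3N, paraformaldehyde, MeCN, reflux), which delivers formaldehyde only to the position next to the phenolic oxygen, should give 3.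

Step 3. The reduction may overrun to the diol or stall as a statistical mixture, and the electron-rich salicyl alcohol may condense with itself on work-up. The fallback sets out from 3 and returns at 4, replacing partial reduction by full reduction and a self-limiting oxidation. Excess NaBH4 at 0 °C should give 2,6-bis(hydroxymethyl)-3,5-dimethoxyphenol F5, handled under neutral conditions. Activated MnO2 in CH2Cl2 at rt should then oxidise one benzylic alcohol; the formyl group so formed is hydrogen-bonded to the phenol and makes the ring less electron-rich, which slows oxidation of the second arm, giving 4.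

**Further compounds**

F1 | step 4 | 5,7-dimethoxy-2-phenyl-2-(trimethylsilyloxy)chroman-8-carbaldehyde (racemic) | O=Cc1c(OC)cc(OC)c2c1OC(c1ccccc1)(O[Si](C)(C)C)CC2
F2 | step 4 | 5,7-dimethoxy-2-phenyl-4H-chromene-8-carbaldehyde | O=Cc1c(OC)cc(OC)c2c1OC(c1ccccc1)=CC2
F3 | step 2 | 2,4,6-trimethoxybenzaldehyde | COc1cc(OC)c(C=O)c(OC)c1
F4 | step 2 | 2-hydroxy-4,6-dimethoxybenzaldehyde | COc1cc(O)c(C=O)c(OC)c1
F5 | step 3 | 2,6-bis(hydroxymethyl)-3,5-dimethoxyphenol | COc1cc(OC)c(CO)c(O)c1CO
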